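The γ-butyrolactone ring (O1, C2(=O), C3, C4, C5) is disconnected at O1–C5. Without O1 it is a 3-substituted cyclobutanone whose two CH2 groups flanking the carbonyl (the future C3 and C5) are diastereotopic. A catalyst-controlled Baeyer–Villiger oxidation inserts O1, enlarges the ring from four to five members and sets C4 (R) in one operation. Its precursor is the cyclobutanone carrying the silylated (2S,3R)-2-aryl-2,3-dihydrobenzofuran-5-ylmethyl group, built from eugenol (whose allyl group supplies the benzylic CH2 and two ring carbons) by auxiliary aldol, quinone-methide cyclisation and dichloroketene cycloaddition. Enolate alkylation with the ring A benzylic bromide and one fluoride deprotection finish the synthesis.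

Key step: step 12

Remark: ring A is the guaiacyl ring bonded to the lactone α-CH2; ring B is the arene of the dihydrobenzofuran. The ring A diol unit is the anti (1S,2S) isomer and its C2 has the opposite sense to C3 of the dihydrobenzofuran, so both units are drawn from one acyl oxazolidinone (9) by two different aldol protocols.
Assumption: aldehyde 10 is a catalogue compound (otherwise one step from vanillin, tBuMe2SiCl/imidazole). Every hydroxyl group is carried as a silyl ether, so one fluoride step ends the synthesis and no hydrogenolysis is run beside the benzylic C–O bonds.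
Assumption: the (S)-phosphoric acid is taken to deliver the (R)-lactone; the sense is to be fixed beforehand on 3-benzylcyclobutanone and the antipodal acid used if required.

Step 1
Reactants: 1 eugenol
Product: 2 5-allyl-2-hydroxy-3-methoxybenzaldehyde
Conditions: MgCl2, Et3N, (CH2O)n, MeCN, reflux
Reagents that add atoms: paraformaldehyde (as formaldehyde) C=O
Why: Casnati–Skattebøl ortho-formylation, in which the magnesium phenoxide delivers formaldehyde to the only free ortho position and a second formaldehyde oxidises the benzylic alkoxide by hydride transfer.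

Step 2
Reactants: 2 5-allyl-2-hydroxy-3-methoxybenzaldehyde
Product: 3 5-allyl-3-methoxy-2-(triisopropylsilyloxy)benzaldehyde
Conditions: iPr3SiOTf, Et3N, CH2Cl2, 0 °C to rt
Reagents that add atoms: triisopropylsilyl triflate CC(C)[Si](OS(=O)(=O)C(F)(F)F)(C(C)C)C(C)C
Why: Silyl ether formation with the reactive triflate on a hindered, hydrogen-bonded phenol; the triisopropylsilyl group should survive ylide, dilute acid, chlorite, enolate and hydride steps and leave with fluoride.

Step 3
Reactants: 3 5-allyl-3-methoxy-2-(triisopropylsilyloxy)benzaldehyde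
Product: 5 2-[5-allyl-3-methoxy-2-(triisopropylsilyloxy)phenyl]acetaldehyde, via enol ether 4 (not isolated)
Conditions: Ph3P(CH2OMe)Cl, KOtBu, THF, 0 °C; then 2 M aq. HCl, THF, 50 °C
Reagents that add atoms: (methoxymethyl)triphenylphosphonium chloride COC[P+](c1ccccc1)(c1ccccc1)c1ccccc1.[Cl-]; water O
Why: Wittig methoxymethylenation followed by enol ether hydrolysis is a standard one-carbon homologation, and the aryl silyl ether and the isolated allyl group are inert to dilute acid.

Step 4
Reactants: 5 2-[5-allyl-3-methoxy-2-(triisopropylsilyloxy)phenyl]acetaldehyde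
Product: 6 2-[5-allyl-3-methoxy-2-(triisopropylsilyloxy)phenyl]acetic acid
Conditions: NaClO2, NaH2PO4, 2-methylbut-2-ene, tBuOH/H2O, 0 °C to rt
Reagents that add atoms: sodium chlorite [Na+].[O-]Cl=O
Why: Pinnick oxidation, with 2-methylbut-2-ene trapping hypochlorous acid so that the allyl group and the electron-rich ring are spared.

Step 5
Reactants: 6 2-[5-allyl-3-methoxy-2-(triisopropylsilyloxy)phenyl]acetic acid; 7 (S)-4-benzyloxazolidin-2-one
Product: 9 (S)-3-{2-[5-allyl-3-methoxy-2-(triisopropylsilyloxy)phenyl]acetyl}-4-benzyloxazolidin-2-one, via mixed pivalic anhydride 8 (not isolated)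
Conditions: tBuCOCl, Et3N, THF, −20 °C; then LiCl, 7, −20 °C to rt
Reagents that add atoms: none
Why: N-acylation of the oxazolidinone through a mixed anhydride, the hindered pivaloyl carbonyl directing attack to the arylacetyl carbonyl.

Step 6
Reactants: 9 (S)-3-{2-[5-allyl-3-methoxy-2-(triisopropylsilyloxy)phenyl]acetyl}-4-benzyloxazolidin-2-one; 10 4-(tert-butyldimethylsilyloxy)-3-methoxybenzaldehyde
Product: 11 (S)-4-benzyl-3-{(2S,3S)-2-[5-allyl-3-methoxy-2-(triisopropylsilyloxy)phenyl]-3-[4-(tert-butyldimethylsilyloxy)-3-methoxyphenyl]-3-hydroxypropanoyl}oxazolidin-2-one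
Conditions: Bu2BOTf, iPr2NEt, CH2Cl2, 0 °C; 10, −78 to 0 °C; then pH 7 buffer, MeOH, 30% H2O2, 0 °C
Reagents that add atoms: none
Why: Evans syn-aldol, in which the Z-dibutylboron enolate reacts through a Zimmerman–Traxler chair on the face away from the auxiliary benzyl group and so sets C2 (the later C3 of the dihydrobenzofuran) as S; the carbinol centre is also set but is re-formed in step 8.

Step 7
Reactants: 11 syn-aldol imide
Product: 12 (1S,2R)-2-[5-allyl-3-methoxy-2-(triisopropylsilyloxy)phenyl]-1-[4-(tert-butyldimethylsilyloxy)-3-methoxyphenyl]propane-1,3-diol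
Conditions: LiBH4, MeOH (1 equiv), THF, 0 °C
Reagents that add atoms: none
Why: Reductive cleavage of the N-acyl oxazolidinone with LiBH4 at the exocyclic carbonyl, which touches no stereocentre (the descriptor at C2 changes only through the priority rules).

Step 8
Reactants: 12 syn-diol bis(aryl silyl ether)
Product: 14 4-[(2S,3R)-5-allyl-3-(hydroxymethyl)-7-methoxy-2,3-dihydrobenzofuran-2-yl]-2-methoxyphenol, via free-phenol tetraol 13 (not isolated)
Conditions: Bu4NF (2.2 equiv), THF, 0 °C; then TsOH·H2O (3 equiv), rt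
Reagents that add atoms: none
Why: Fluoride frees both phenols, and acid then turns the p-hydroxybenzylic alcohol into a p-quinone methide that the ortho phenol captures in a 5-exo-trig oxa-Michael cyclisation; the untouched C3 (R) places the aryl group trans, so C2 forms as S under both kinetic and thermodynamic control.

Step 9
Reactants: 14 dihydrobenzofuran phenol alcohol
Product: 15 (2S,3R)-5-allyl-2-[4-(tert-butyldimethylsilyloxy)-3-methoxyphenyl]-3-[(tert-butyldimethylsilyloxy)methyl]-7-methoxy-2,3-dihydrobenzofuran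
Conditions: tBuMe2SiCl, imidazole, DMF, rt
Reagents that add atoms: tert-butyldimethylsilyl chloride CC(C)(C)[Si](C)(C)Cl
Why: Standard silylation of the phenol and the primary alcohol, giving base-stable, non-acidic protection for the ketene, oxidation and enolate steps.

Step 10
Reactants: 15 bis-silylated 5-allyl dihydrobenzofuran; 16 trichloroacetyl chloride
Product: 17 2,2-dichloro-3-{[(2S,3R)-2-[4-(tert-butyldimethylsilyloxy)-3-methoxyphenyl]-3-[(tert-butyldimethylsilyloxy)methyl]-7-methoxy-2,3-dihydrobenzofuran-5-yl]methyl}cyclobutanone (both epimers at the ring carbon)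
Conditions: Zn/Cu couple, Cl3CCOCl (slow addition), Et2O/DME, rt, sonication
Reagents that add atoms: none
Why: Thermal [2+2] cycloaddition of dichloroketene (from zinc dechlorination of 16) to the terminal alkene, the ketene carbonyl carbon bonding to the terminal CH2; the new ring stereocentre is uncontrolled but becomes non-stereogenic in step 11, and DME ties up ZnCl2.

Step 11
Reactants: 17 dichlorocyclobutanone
Product: 18 3-{[(2S,3R)-2-[4-(tert-butyldimethylsilyloxy)-3-methoxyphenyl]-3-[(tert-butyldimethylsilyloxy)methyl]-7-methoxy-2,3-dihydrobenzofuran-5-yl]methyl}cyclobutanone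
Conditions: Zn dust, NH4Cl, MeOH, rt
Reagents that add atoms: none
Why: Zinc-mediated reductive dechlorination of the α,α-dichloroketone through zinc enolates, under conditions mild enough for both silyl ethers.

Step 12
Reactants: 18 3-(dihydrobenzofuran-5-ylmethyl)cyclobutanone
Product: 19 (R)-4-{[(2S,3R)-2-[4-(tert-butyldimethylsilyloxy)-3-methoxyphenyl]-3-[(tert-butyldimethylsilyloxy)methyl]-7-methoxy-2,3-dihydrobenzofuran-5-yl]methyl}dihydrofuran-2(3H)-one
Conditions: (S)-3,3′-bis(pyren-1-yl)-H8-BINOL phosphoric acid (10 mol%), 30% aq. H2O2 (1.5 equiv), CHCl3, −40 °C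
Reagents that add atoms: hydrogen peroxide OO
Why: The bifunctional phosphoric acid activates both ketone and H2O2, a catalyst-bound Criegee adduct forms, and the CH2 group lying antiperiplanar to the O–O bond migrates from carbon to oxygen with loss of water; the closest known reaction type is the phosphoric acid-catalysed Baeyer–Villiger desymmetrisation of 3-substituted cyclobutanones with aqueous H2O2. The five-membered lactone arises by ring expansion (a 1,2-shift inserting O1 into the C2–C5 bond of the four-membered ring), not by an exo or endo cyclisation. C4 becomes stereogenic only through the choice between the two diastereotopic methylenes, and the chiral pocket of the catalyst makes this choice, because the dihydrobenzofuran centres are too remote to bias it. The step needs diastereotopic-group selectivity and chemoselectivity; both α-carbons are CH2, so no regiochemical question arises, and the ring strain lets H2O2 react at low temperature without touching the electron-rich arenes or the silyl ethers.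

Step 13
Reactants: 9 (S)-3-{2-[5-allyl-3-methoxy-2-(triisopropylsilyloxy)phenyl]acetyl}-4-benzyloxazolidin-2-one; 10 4-(tert-butyldimethylsilyloxy)-3-methoxybenzaldehyde
Product: 21 (S)-4-benzyl-3-{(2R,3S)-2-[5-allyl-3-methoxy-2-(triisopropylsilyloxy)phenyl]-3-[4-(tert-butyldimethylsilyloxy)-3-methoxyphenyl]-3-hydroxypropanoyl}oxazolidin-2-one, via O-trimethylsilyl aldol adduct 20 (not isolated)
Conditions: MgCl2 (20 mol%), Et3N, Me3SiCl, EtOAc, rt; then PPTS (cat.), MeOH, 0 °C
Reagents that add atoms: none
Why: Magnesium halide-catalysed direct anti-aldol of an N-acyl oxazolidinone with an aromatic aldehyde, in which the chelated magnesium Z-enolate reacts on the face opposite the benzyl group through a boat-like transition state to set C2 (R) and C3 (S), with silylation of the aldolate turning the catalyst over.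

Step 14
Reactants: 21 anti-aldol imide
Product: 22 (1S,2S)-2-[5-allyl-3-methoxy-2-(triisopropylsilyloxy)phenyl]-1-[4-(tert-butyldimethylsilyloxy)-3-methoxyphenyl]propane-1,3-diol
Conditions: LiBH4, MeOH (1 equiv), THF, 0 °C
Reagents that add atoms: none
Why: Reductive cleavage of the N-acyl oxazolidinone as in step 7, leaving both stereocentres untouched.

Step 15
Reactants: 22 anti-diol
Product: 23 bis(tert-butyldimethylsilyl) ether of 22: (1S,2S)-1,3-bis(tert-butyldimethylsilyloxy)-2-[5-allyl-3-methoxy-2-(triisopropylsilyloxy)phenyl]-1-[4-(tert-butyldimethylsilyloxy)-3-methoxyphenyl]propane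
Conditions: tBuMe2SiOTf, 2,6-lutidine, CH2Cl2, −78 to 0 °C
Reagents that add atoms: tert-butyldimethylsilyl triflate CC(C)(C)[Si](C)(C)OS(=O)(=O)C(F)(F)F
Why: Silylation with the triflate protects the primary and the hindered benzylic alcohol in one operation under non-ionising, buffered conditions.

Step 16
Reactants: 23 allyl arene
Product: 24 (E)-prop-1-enyl arene: 23 with the allyl group moved into conjugation with ring A
Conditions: RuHCl(CO)(PPh3)3 (3 mol%), toluene, 80 °C
Reagents that add atoms: none
Why: Ruthenium hydride-catalysed olefin isomerisation (hydrometalation and β-hydride elimination) should move the double bond into conjugation with the arene, the thermodynamically preferred position.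

Step 17
Reactants: 24 prop-1-enyl arene
Product: 26 ring A benzylic alcohol: 3-[(1S,2S)-1,3-bis(tert-butyldimethylsilyloxy)-1-[4-(tert-butyldimethylsilyloxy)-3-methoxyphenyl]propan-2-yl]-5-methoxy-4-(triisopropylsilyloxy)benzyl alcohol, via aryl aldehyde 25 (not isolated)
Conditions: O3, CH2Cl2/MeOH, −78 °C (Sudan Red 7B end point); then NaBH4, −78 to 0 °C
Reagents that add atoms: ozone [O-][O+]=O
Why: Ozonolysis with reductive borohydride work-up, in which the conjugated styrenyl alkene should react with ozone far faster than the alkoxy arenes and the indicator dye marks the end point.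

Step 18
Reactants: 26 ring A benzylic alcohol
Product: 27 ring A benzylic bromide: 3-[(1S,2S)-1,3-bis(tert-butyldimethylsilyloxy)-1-[4-(tert-butyldimethylsilyloxy)-3-methoxyphenyl]propan-2-yl]-5-methoxy-4-(triisopropylsilyloxy)benzyl bromide
Conditions: CBr4, PPh3, CH2Cl2, 0 °C; used at once
Reagents that add atoms: carbon tetrabromide BrC(Br)(Br)Br
Why: Appel bromination converts the primary benzylic alcohol under neutral conditions that leave the silyl ethers and the ionisable benzylic silyl ether intact.

Step 19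
Reactants: 19 (R)-4-(dihydrobenzofuran-5-ylmethyl)butyrolactone; 27 ring A benzylic bromide
Product: 28 hexasilyl ether of the target: (3R,4R)-3-(ring A benzyl)-4-(dihydrobenzofuran-5-ylmethyl)dihydrofuran-2(3H)-one carrying five tert-butyldimethylsilyl ethers and one triisopropylsilyl ether
Conditions: LiN(SiMe3)2, THF, −78 °C; then 27, DMPU, −78 to −40 °C
Reagents that add atoms: none
Why: Alkylation of the lactone lithium enolate with a benzylic bromide, the electrophile approaching the enolate face anti to the C4 substituent so that C3 forms as R (trans), as in the usual construction of trans-α,β-dibenzylbutyrolactones.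

Step 20
Reactants: 28 hexasilyl ether of the target
Product: 29 CNP0186558.2 (target)
Conditions: Bu4NF, AcOH (1:1, excess), THF, 0 °C to rt
Reagents that add atoms: none
Why: Fluoride-mediated desilylation removes all six silyl groups, and the acetic acid buffer keeps the phenols protonated so that neither quinone-methide formation nor lactone epimerisation is promoted.

Compound list
1 | eugenol | C=CCc1ccc(O)c(OC)c1 | starting material
2 | 5-allyl-2-hydroxy-3-methoxybenzaldehyde | C=CCc1cc(C=O)c(O)c(OC)c1 | intermediate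
3 | 5-allyl-3-methoxy-2-(triisopropylsilyloxy)benzaldehyde | C=CCc1cc(C=O)c(O[Si](C(C)C)(C(C)C)C(C)C)c(OC)c1 | intermediate
4 | enol ether: 5-allyl-1-methoxy-3-(2-methoxyvinyl)-2-(triisopropylsilyloxy)benzene (E/Z) | C=CCc1cc(C=COC)c(O[Si](C(C)C)(C(C)C)C(C)C)c(OC)c1 | intermediate
5 | 2-[5-allyl-3-methoxy-2-(triisopropylsilyloxy)phenyl]acetaldehyde | C=CCc1cc(CC=O)c(O[Si](C(C)C)(C(C)C)C(C)C)c(OC)c1 | intermediate
6 | 2-[5-allyl-3-methoxy-2-(triisopropylsilyloxy)phenyl]acetic acid | C=CCc1cc(CC(=O)O)c(O[Si](C(C)C)(C(C)C)C(C)C)c(OC)c1 | intermediate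
7 | (S)-4-benzyloxazolidin-2-one | O=C1N[C@@H](Cc2ccccc2)CO1 | starting material
8 | mixed pivalic anhydride of 6 | C=CCc1cc(CC(=O)OC(=O)C(C)(C)C)c(O[Si](C(C)C)(C(C)C)C(C)C)c(OC)c1 | intermediate
9 | (S)-3-{2-[5-allyl-3-methoxy-2-(triisopropylsilyloxy)phenyl]acetyl}-4-benzyloxazolidin-2-one | C=CCc1cc(CC(=O)N2[C@@H](Cc3ccccc3)COC2=O)c(O[Si](C(C)C)(C(C)C)C(C)C)c(OC)c1 | intermediate
10 | 4-(tert-butyldimethylsilyloxy)-3-methoxybenzaldehyde | COc1cc(C=O)ccc1O[Si](C)(C)C(C)(C)C | starting material
11 | (2S,3S) syn-aldol imide | COc1cc([C@@H](O)[C@@H](C(=O)N2[C@@H](Cc3ccccc3)COC2=O)c2cc(CC=C)cc(OC)c2O[Si](C(C)C)(C(C)C)C(C)C)ccc1O[Si](C)(C)C(C)(C)C | intermediate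
12 | (1S,2R) syn-diol, both phenols silylated | COc1cc([C@@H](O)[C@@H](CO)c2cc(CC=C)cc(OC)c2O[Si](C(C)C)(C(C)C)C(C)C)ccc1O[Si](C)(C)C(C)(C)C | intermediate
13 | (1S,2R)-2-(5-allyl-2-hydroxy-3-methoxyphenyl)-1-(4-hydroxy-3-methoxyphenyl)propane-1,3-diol | COc1cc([C@@H](O)[C@@H](CO)c2cc(CC=C)cc(OC)c2O)ccc1O | intermediate
14 | 4-[(2S,3R)-5-allyl-3-(hydroxymethyl)-7-methoxy-2,3-dihydrobenzofuran-2-yl]-2-methoxyphenol | C=CCc1cc(OC)c2c(c1)[C@H](CO)[C@@H](c1ccc(O)c(OC)c1)O2 | intermediate
15 | bis(tert-butyldimethylsilyl) ether of 14 | C=CCc1cc(OC)c2c(c1)[C@H](CO[Si](C)(C)C(C)(C)C)[C@@H](c1ccc(O[Si](C)(C)C(C)(C)C)c(OC)c1)O2 | intermediate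
16 | trichloroacetyl chloride | ClC(Cl)(Cl)C(Cl)=O | starting material
17 | 2,2-dichloro-3-(dihydrobenzofuran-5-ylmethyl)cyclobutanone (epimers at the ring carbon) | O=C1CC(Cc2cc(OC)c3c(c2)[C@H](CO[Si](C)(C)C(C)(C)C)[C@@H](c2ccc(O[Si](C)(C)C(C)(C)C)c(OC)c2)O3)C1(Cl)Cl | intermediate
18 | 3-(dihydrobenzofuran-5-ylmethyl)cyclobutanone (key-step precursor) | O=C1CC(Cc2cc(OC)c3c(c2)[C@H](CO[Si](C)(C)C(C)(C)C)[C@@H](c2ccc(O[Si](C)(C)C(C)(C)C)c(OC)c2)O3)C1 | intermediate
19 | (R)-4-(dihydrobenzofuran-5-ylmethyl)dihydrofuran-2(3H)-one (key-step product) | O=C1C[C@@H](Cc2cc(OC)c3c(c2)[C@H](CO[Si](C)(C)C(C)(C)C)[C@@H](c2ccc(O[Si](C)(C)C(C)(C)C)c(OC)c2)O3)CO1 | intermediate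
20 | O-trimethylsilyl ether of the (2R,3S) anti-aldol imide | COc1cc([C@@H](O[Si](C)(C)C)[C@H](C(=O)N2[C@@H](Cc3ccccc3)COC2=O)c2cc(CC=C)cc(OC)c2O[Si](C(C)C)(C(C)C)C(C)C)ccc1O[Si](C)(C)C(C)(C)C | intermediate
21 | (2R,3S) anti-aldol imide | COc1cc([C@@H](O)[C@H](C(=O)N2[C@@H](Cc3ccccc3)COC2=O)c2cc(CC=C)cc(OC)c2O[Si](C(C)C)(C(C)C)C(C)C)ccc1O[Si](C)(C)C(C)(C)C | intermediate
22 | (1S,2S) anti-diol, both phenols silylated | COc1cc([C@@H](O)[C@H](CO)c2cc(CC=C)cc(OC)c2O[Si](C(C)C)(C(C)C)C(C)C)ccc1O[Si](C)(C)C(C)(C)C | intermediate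
23 | bis(tert-butyldimethylsilyl) ether of 22 | COc1cc([C@@H](O[Si](C)(C)C(C)(C)C)[C@H](CO[Si](C)(C)C(C)(C)C)c2cc(CC=C)cc(OC)c2O[Si](C(C)C)(C(C)C)C(C)C)ccc1O[Si](C)(C)C(C)(C)C | intermediate
24 | (E)-prop-1-enyl isomer of 23 | COc1cc([C@@H](O[Si](C)(C)C(C)(C)C)[C@H](CO[Si](C)(C)C(C)(C)C)c2cc(/C=C/C)cc(OC)c2O[Si](C(C)C)(C(C)C)C(C)C)ccc1O[Si](C)(C)C(C)(C)C | intermediate
25 | ring A benzaldehyde | COc1cc([C@@H](O[Si](C)(C)C(C)(C)C)[C@H](CO[Si](C)(C)C(C)(C)C)c2cc(C=O)cc(OC)c2O[Si](C(C)C)(C(C)C)C(C)C)ccc1O[Si](C)(C)C(C)(C)C | intermediate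
26 | ring A benzylic alcohol | COc1cc([C@@H](O[Si](C)(C)C(C)(C)C)[C@H](CO[Si](C)(C)C(C)(C)C)c2cc(CO)cc(OC)c2O[Si](C(C)C)(C(C)C)C(C)C)ccc1O[Si](C)(C)C(C)(C)C | intermediate
27 | ring A benzylic bromide | COc1cc([C@@H](O[Si](C)(C)C(C)(C)C)[C@H](CO[Si](C)(C)C(C)(C)C)c2cc(CBr)cc(OC)c2O[Si](C(C)C)(C(C)C)C(C)C)ccc1O[Si](C)(C)C(C)(C)C | intermediate
28 | hexasilyl ether of the target, (3R,4R)-lactone | COc1cc([C@@H](O[Si](C)(C)C(C)(C)C)[C@H](CO[Si](C)(C)C(C)(C)C)c2cc(C[C@H]3C(=O)OC[C@@H]3Cc3cc(OC)c4c(c3)[C@H](CO[Si](C)(C)C(C)(C)C)[C@@H](c3ccc(O[Si](C)(C)C(C)(C)C)c(OC)c3)O4)cc(OC)c2O[Si](C(C)C)(C(C)C)C(C)C)ccc1O[Si](C)(C)C(C)(C)C | intermediate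
29 | CNP0186558.2 | COc1cc([C@@H](O)[C@H](CO)c2cc(C[C@H]3C(=O)OC[C@@H]3Cc3cc(OC)c4c(c3)[C@H](CO)[C@@H](c3ccc(O)c(OC)c3)O4)cc(OC)c2O)ccc1O | target

Total step count: 20. Longest linear sequence: 14 steps (steps 1–12, 19 and 20, from eugenol).

Steps most likely to fail

Step 12. The catalyst may distinguish the two diastereotopic methylene groups only moderately when the 3-substituent is a benzyl-type group and not an aryl group. Oxygen insertion on the wrong side would then give the C4 epimer as a remote diastereomer that is hard to remove. The fallback sets out from 18 and returns at 19. Diastereoselective deprotonation of 18 with the chiral lithium amide LiN[(S)-CH(Me)Ph]2 (or its antipode, fixed on a model ketone) in THF at −100 °C with Me3SiCl present would give the (R)-configured trimethylsilyl enol ether F1. Ozonolysis of the enol double bond (O3, CH2Cl2/MeOH, −78 °C), NaBH4 reduction of the aldehyde end and mild acidification would give the hydroxy acid F2, which closes to lactone 19. The stereocentre is then set by a chiral base instead of an oxidation catalyst.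

Step 13. With the more acidic α-aryl imide, the magnesium enolate may give poor anti/syn and facial selectivity. Retro-aldol before silylation or epimerisation at C2 would also erode the (2R,3S) adduct. The fallback sets out from 6 and returns at 22. It replaces the chelating oxazolidinone by a thiazolidinethione auxiliary that reacts through a non-chelated enolate with the opposite anti sense and is cleaved by borohydride under nearly neutral conditions. Acid 6 is coupled (EDC·HCl, DMAP, CH2Cl2) with (R)-4-benzylthiazolidine-2-thione to give the N-acyl thiazolidinethione F3. The MgBr2·OEt2-catalysed direct aldol with 10 (Et3N, Me3SiCl, EtOAc) would give the silylated adduct F4 and, after PPTS/MeOH, the anti-aldol F5. NaBH4 in THF/EtOH then releases diol 22.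

Step 10. The monosubstituted alkene is a sluggish partner for dichloroketene, so ketene oligomerisation may outrun the cycloaddition. ZnCl2 may also open or epimerise the acid-labile 2-aryl dihydrobenzofuran or strip a silyl ether. The fallback sets out from 15 and returns at 18, bypassing 17 and the dechlorination. A keteniminium [2+2] cycloaddition (N,N-dimethylacetamide, Tf2O, 2,4,6-collidine, 1,2-dichloroethane, reflux) would give the cyclobutaniminium triflate F6. Hydrolysis with aqueous NaHCO3 then gives cyclobutanone 18 directly.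

Further compounds
F1 | step 12 | (R)-3-(dihydrobenzofuran-5-ylmethyl)-1-(trimethylsilyloxy)cyclobut-1-ene | C[Si](C)(C)OC1=C[C@H](Cc2cc(OC)c3c(c2)[C@H](CO[Si](C)(C)C(C)(C)C)[C@@H](c2ccc(O[Si](C)(C)C(C)(C)C)c(OC)c2)O3)C1
F2 | step 12 | (R)-4-hydroxy-3-(dihydrobenzofuran-5-ylmethyl)butanoic acid | OC(=O)C[C@@H](Cc2cc(OC)c3c(c2)[C@H](CO[Si](C)(C)C(C)(C)C)[C@@H](c2ccc(O[Si](C)(C)C(C)(C)C)c(OC)c2)O3)CO
F3 | step 13 | (R)-3-{2-[5-allyl-3-methoxy-2-(triisopropylsilyloxy)phenyl]acetyl}-4-benzylthiazolidine-2-thione | C=CCc1cc(CC(=O)N2[C@H](Cc3ccccc3)CSC2=S)c(O[Si](C(C)C)(C(C)C)C(C)C)c(OC)c1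
F4 | step 13 | O-trimethylsilyl ether of the (2R,3S) anti-aldol thiazolidinethione | COc1cc([C@@H](O[Si](C)(C)C)[C@H](C(=O)N2[C@H](Cc3ccccc3)CSC2=S)c2cc(CC=C)cc(OC)c2O[Si](C(C)C)(C(C)C)C(C)C)ccc1O[Si](C)(C)C(C)(C)C
F5 | step 13 | (2R,3S) anti-aldol thiazolidinethione | COc1cc([C@@H](O)[C@H](C(=O)N2[C@H](Cc3ccccc3)CSC2=S)c2cc(CC=C)cc(OC)c2O[Si](C(C)C)(C(C)C)C(C)C)ccc1O[Si](C)(C)C(C)(C)C
F6 | step 10 | N,N-dimethyl-3-(dihydrobenzofuran-5-ylmethyl)cyclobutaniminium triflate | C[N+](C)=C1CC(Cc2cc(OC)c3c(c2)[C@H](CO[Si](C)(C)C(C)(C)C)[C@@H](c2ccc(O[Si](C)(C)C(C)(C)C)c(OC)c2)O3)C1.[O-]S(=O)(=O)C(F)(F)F
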